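Assumption: the target is read from the SMILES as the achiral 5,7,4'-trihydroxy-6,2',5'-trimethoxyflavone, and compounds 1 and 8 are taken as catalogue chemicals.

## Structural features

The target is a flavone: a benzo ring A fused to a 4-pyranone ring C (O1, C2, C3, C4, C4a, C8a), with an aryl ring B attached through the C2–C1' bond, and no stereocenter. Ring A carries 5-OH (chelated to the C4 carbonyl), 6-OMe and 7-OH, so C8–H is its only hydrogen. Ring B carries 2'-OMe, 4'-OH and 5'-OMe, so only C3'–H and C6'–H remain. Three hydroxyls and three methoxyls sit on two electron-rich rings, so the O-methyl pattern cannot be set by late selective methylation or demethylation and must come in with the building blocks, with the three hydroxyls masked by one removable group. Fragile points are the free phenols of the oxygen-rich ring B (air oxidation), the reducible C2=C3 bond, the aryl methyl ethers towards Lewis acids, and ring C, whose opening and reclosure in hot strong acid would exchange the 6-methoxy for an 8-methoxy arrangement. The real difficulty is twofold: the C6 versus C8 regiochemistry on ring A, and the C2–C1' bond that joins an electron-poor heterocyclic carbon to a tetrasubstituted ring B at one defined carbon. The key step exploits that C1' lies para to O4' and ortho to the C2' methoxy group, which makes it the most nucleophilic C–H position of a 2,5-dimethoxyphenol ether. C2 of ring C is the β-carbon of the chromone enone and bears a hydrogen in the parent chromone, so the two rings can be joined C2–H to C1'–H with no halide, boron or carbonyl handle on either carbon.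

## Logic of the disconnections

11 to 10: the three O–benzyl bonds at O5, O7 and O4' are cut. One protecting group for all three phenols allows a single final deprotection and keeps the three methyl ethers distinct from the start. The forward step must cleave benzyl ethers without reducing C2=C3 or touching the methyl ethers.

10 to 7 and 9: the C2–C1' bond is cut. In one sentence: C2–H of 7 and C5–H of 9 are joined by a palladium-catalysed twofold C–H coupling. The cut separates the tricyclic array into a bicyclic 2-unsubstituted chromone and a simple arene, and ring B needs no carbon handle (no aldehyde, acid or alkyne) and no halide. The forward step must select C2 over C3 and C8 on 7, C5 over C3 and C6 on 9, and cross-coupling over homocoupling of 9.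

9 to 8: the O–benzyl bond is cut. This leaves a purchasable phenol whose oxygen pattern already is that of ring B. The forward step is a simple etherification.

7 to 5 (through 6): the O1–C2 and C2–C3 bonds are cut, which removes one carbon at the formate oxidation level. This reduces ring C to an ortho-hydroxy methyl ketone. The demand is that the 6-OH of 5 is the only free phenol, so that ring closure can only give the 6-methoxy and not the 8-methoxy chromone.

5 to 4: the O–CH3 bond on the C3 oxygen is cut. The forward methylation must distinguish the free 3-OH from the carbonyl-chelated 6-OH.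

4 to 2 (through 3): the aryl C3–O bond is cut. C3 is the position para to the only free phenol of 2, where a persulfate oxidation is expected to attack. The forward step must be para-selective and spare the benzyl ethers.

2 to 1: two O–benzyl bonds are cut, leading to a purchasable symmetrical triol ketone. The forward step must leave one ortho hydroxyl, which chelation to the carbonyl makes the least reactive.

## Other disconnections considered

Alternative 1: Baker–Venkataraman, the route most chemists would draw first. The cuts are C2–C3 and O1–C2. Forward: 5 is O-acylated with 4-(benzyloxy)-2,5-dimethoxybenzoyl chloride A1 to the aryl ester A2, base moves the aroyl group to carbon to give the 1,3-diketone A3, and acid cyclodehydration gives 10. A1 needs three further operations on 9 (formylation, oxidation, chlorination), so the count rises to about eleven steps against seven. The enolate of A2 is flanked by two ortho substituents, which should slow the acyl shift. The closing dehydration in strong acid is the condition under which the 5-O-benzyl group and the ring A regiochemistry are most at risk. The plan also makes no use of the innate nucleophilicity of C1'.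

Alternative 2: carbonylative annulation. The cuts are C4–C4a, C3–C4 and O1–C2. Forward: 3,5-bis(benzyloxy)-2-iodo-4-methoxyphenol A4, carbon monoxide and 1-(benzyloxy)-4-ethynyl-2,5-dimethoxybenzene A5 are combined under palladium catalysis to give 10 through an ortho-hydroxyaryl ynone. Three bonds form in one step, but both partners must be prefunctionalized. A4 needs a separate multistep ring A synthesis plus a regioselective iodination, and A5 needs a formylation and a homologation of 9. The ynone can also close in the 5-exo mode to an aurone, so the ring size of ring C is not secured by the substrate.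

Alternative 3: symmetry-based Friedel–Crafts closure. The cuts are C4–C4a and O1–C2. Forward: 3,5-bis(benzyloxy)-4-methoxyphenol A6 is added to ethyl 3-[4-(benzyloxy)-2,5-dimethoxyphenyl]prop-2-ynoate A7, the ester is saponified to the (Z)-3-aryloxycinnamic acid A8, and intramolecular acylation at either of the two equivalent ortho C–H positions of ring A gives 10. The symmetry of A6 settles the C6 versus C8 question elegantly. Against it, A6 and A7 each take several steps, only the Z isomer of A8 can close, and the ring closure needs a strong protic or Lewis acid, under which benzyl aryl ethers are expected to cleave or migrate. The chosen plan is shorter and runs its bond-forming step in a weak carboxylic acid.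

Key step: step 6

## Route

Step 1
Reactants: 1 2',4',6'-trihydroxyacetophenone
Product: 2 1-[2,4-bis(benzyloxy)-6-hydroxyphenyl]ethan-1-one
Conditions: BnBr (2.05 equiv), K2CO3 (2.2 equiv), DMF, 0 °C to rt
Reagents that add atoms: benzyl bromide, BrCc1ccccc1
Why: Williamson O-benzylation; the 4-OH (para to the acetyl group) and one of the two equivalent ortho hydroxyls react, while the remaining ortho hydroxyl is hydrogen-bonded to the carbonyl and is the least nucleophilic, so alkylation should stop at the bis-ether.

Step 2
Reactants: 2 1-[2,4-bis(benzyloxy)-6-hydroxyphenyl]ethan-1-one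
Product: 4 1-[2,4-bis(benzyloxy)-3,6-dihydroxyphenyl]ethan-1-one, via aryl potassium sulfate 3 (not isolated)
Conditions: K2S2O8 (1.2 equiv), aq KOH, pyridine, 0 °C to rt; then aq HCl, Na2SO3, toluene, 80 °C
Reagents that add atoms: potassium peroxodisulfate, [K+].[K+].[O-]S(=O)(=O)OOS(=O)(=O)[O-]
Why: Elbs persulfate oxidation; the phenolate of 2 attacks the peroxide oxygen through C3, the only free carbon para to the phenolic oxygen and activated by both flanking benzyloxy groups, and the aryl sulfate 3 is then hydrolysed by dilute acid to the hydroquinone. Benzyl ethers and the ketone should tolerate cold aqueous alkali and brief warm dilute acid.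

Step 3
Reactants: 4 1-[2,4-bis(benzyloxy)-3,6-dihydroxyphenyl]ethan-1-one
Product: 5 1-[2,4-bis(benzyloxy)-6-hydroxy-3-methoxyphenyl]ethan-1-one
Conditions: MeI (1.1 equiv), K2CO3 (1.1 equiv), acetone, rt to 40 °C
Reagents that add atoms: iodomethane, CI
Why: Chemoselective Williamson methylation; the 3-OH is a free phenol, whereas the 6-OH is chelated to the acetyl carbonyl and should react much more slowly with one equivalent of MeI under weak base.

Step 4
Reactants: 5 1-[2,4-bis(benzyloxy)-6-hydroxy-3-methoxyphenyl]ethan-1-one
Product: 7 5,7-bis(benzyloxy)-6-methoxy-4H-chromen-4-one, via enaminone 6 (not isolated)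
Conditions: Me2NCH(OMe)2 (3 equiv), toluene, 100 °C; then aq HCl, CH2Cl2, rt
Reagents that add atoms: N,N-dimethylformamide dimethyl acetal, COC(OC)N(C)C
Why: Enaminone route to chromones; the methyl ketone condenses with the amide acetal to the vinylogous amide 6, and acid-promoted conjugate addition of the ortho phenol with loss of dimethylamine closes ring C. Because the 6-OH is the only free phenol, closure can only give the 6-methoxy chromone.

Step 5
Reactants: 8 2,5-dimethoxyphenol
Product: 9 2-(benzyloxy)-1,4-dimethoxybenzene
Conditions: BnBr (1.1 equiv), K2CO3 (1.5 equiv), DMF, rt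
Reagents that add atoms: benzyl bromide, BrCc1ccccc1
Why: Williamson benzylation of the single phenol; the benzyl ether keeps the oxygen a strong para director for step 6 and is removed together with the two ring A benzyl groups at the end.

Step 6
Reactants: 7 5,7-bis(benzyloxy)-6-methoxy-4H-chromen-4-one; 9 2-(benzyloxy)-1,4-dimethoxybenzene
Product: 10 5,7-bis(benzyloxy)-2-[4-(benzyloxy)-2,5-dimethoxyphenyl]-6-methoxy-4H-chromen-4-one
Conditions: Pd(O2CCF3)2 (15 mol%), AgOAc (3 equiv), CsO2CCMe3 (1 equiv), Me3CCO2H, 9 (6 equiv, excess recovered), 100 °C
Reagents that add atoms: none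
Why: Palladium-catalysed twofold C–H (dehydrogenative) coupling, the closest known reaction type being the C2 arylation of chromones by arenes with a divalent palladium carboxylate and a silver carboxylate oxidant in pivalic acid. The electrophilic palladium carboxylate should metalate 9 at C5 (carboxylate-assisted, arenium-like), the aryl–palladium species then adds across C2=C3 of 7 with the aryl group delivered to the enone β-carbon C2, the C3 palladium enolate equilibrates through its oxygen-bound form and loses the C2 hydrogen by β-hydride elimination, and AgOAc returns zerovalent palladium to the divalent state. No ring is closed and no stereocenter is formed, so the step only needs site selectivity on each partner and cross-coupling over homocoupling. On 9, C5 is para to the benzyloxy oxygen, ortho to the C4 methoxy group and has only one ortho substituent, whereas C3 lies between two alkoxy groups and C6 has a single ortho oxygen donor, so both electronics and sterics point to C5, which becomes C1' with the 2', 4' and 5' oxygens in their places. On 7, aryl transfer to C2 follows from the polarity of the enone, and C8–H, the only hydrogen on ring A, sits on an acyl-deactivated ring between two oxygen substituents and should be metalated far more slowly than 9, which is used in excess. The unactivated phenyl rings of the benzyl ethers are much poorer substrates for electrophilic palladation than the trialkoxyarene, and benzyl aryl ethers should tolerate the weak acid pivalic acid. If the enolate is protonated instead, the resulting flavanone is dehydrogenated to 10 by the same palladium and silver system, so both branches converge.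

Step 7
Reactants: 10 5,7-bis(benzyloxy)-2-[4-(benzyloxy)-2,5-dimethoxyphenyl]-6-methoxy-4H-chromen-4-one
Product: 11 5,7-dihydroxy-2-(4-hydroxy-2,5-dimethoxyphenyl)-6-methoxy-4H-chromen-4-one
Conditions: H2 (1 atm), 10% Pd/C, THF–MeOH, rt; work-up under argon
Reagents that add atoms: none
Why: Catalytic hydrogenolysis of three benzyl aryl ethers; aryl methyl ethers are inert, and the conjugated C2=C3 bond of a flavone is reduced much more slowly than O-benzyl bonds are cleaved, so the reaction is stopped at full debenzylation.

## Compound list

1 | 2',4',6'-trihydroxyacetophenone | CC(=O)c1c(O)cc(O)cc1O | starting material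
2 | 1-[2,4-bis(benzyloxy)-6-hydroxyphenyl]ethan-1-one | CC(=O)c1c(O)cc(OCc2ccccc2)cc1OCc1ccccc1 | intermediate
3 | potassium 3-acetyl-2,6-bis(benzyloxy)-4-hydroxyphenyl sulfate | CC(=O)c1c(O)cc(OCc2ccccc2)c(OS(=O)(=O)[O-])c1OCc1ccccc1.[K+] | intermediate (not isolated)
4 | 1-[2,4-bis(benzyloxy)-3,6-dihydroxyphenyl]ethan-1-one | CC(=O)c1c(O)cc(OCc2ccccc2)c(O)c1OCc1ccccc1 | intermediate
5 | 1-[2,4-bis(benzyloxy)-6-hydroxy-3-methoxyphenyl]ethan-1-one | CC(=O)c1c(O)cc(OCc2ccccc2)c(OC)c1OCc1ccccc1 | intermediate
6 | (E)-1-[2,4-bis(benzyloxy)-6-hydroxy-3-methoxyphenyl]-3-(dimethylamino)prop-2-en-1-one | CN(C)/C=C/C(=O)c1c(O)cc(OCc2ccccc2)c(OC)c1OCc1ccccc1 | intermediate (not isolated)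
7 | 5,7-bis(benzyloxy)-6-methoxy-4H-chromen-4-one | O=c1ccoc2cc(OCc3ccccc3)c(OC)c(OCc3ccccc3)c12 | intermediate
8 | 2,5-dimethoxyphenol | COc1ccc(OC)c(O)c1 | starting material
9 | 2-(benzyloxy)-1,4-dimethoxybenzene | COc1ccc(OC)c(OCc2ccccc2)c1 | intermediate
10 | 5,7-bis(benzyloxy)-2-[4-(benzyloxy)-2,5-dimethoxyphenyl]-6-methoxy-4H-chromen-4-one | COc1cc(-c2cc(=O)c3c(OCc4ccccc4)c(OC)c(OCc4ccccc4)cc3o2)c(OC)cc1OCc1ccccc1 | intermediate
11 | 5,7-dihydroxy-2-(4-hydroxy-2,5-dimethoxyphenyl)-6-methoxy-4H-chromen-4-one | COc1cc(-c2cc(=O)c3c(O)c(OC)c(O)cc3o2)c(OC)cc1O | target

## Step count and risks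

Total step count: 7. Longest linear sequence: 6 steps (steps 1, 2, 3, 4, 6, 7, from 1 to 11); step 5 is the one-step side branch.

Least certain steps:

Step 6 (key step). The most likely failure is oxidative homocoupling of the electron-rich arene, which consumes 9 and the silver oxidant before the chromone is arylated. Conversion may also be low because the three donor groups on ring A make the enone of 7 less electrophilic, and some 5-O-benzyl cleavage in hot carboxylic acid is possible. Fallback, from 5 and 9, returning at 10: 9 is formylated under Vilsmeier–Haack conditions (POCl3, DMF) at the same C5 position to give 4-(benzyloxy)-2,5-dimethoxybenzaldehyde F1. Claisen–Schmidt condensation of F1 with 5 (KOH, EtOH) should give the chalcone (E)-1-[2,4-bis(benzyloxy)-6-hydroxy-3-methoxyphenyl]-3-[4-(benzyloxy)-2,5-dimethoxyphenyl]prop-2-en-1-one F2. Oxidative cyclization of F2 (catalytic I2, DMSO, 120 °C) then gives 10. Ring C is built around the aryl group here, so no C–H coupling is needed.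

Step 2. Persulfate attack is slow on a phenolate conjugated to an ortho acetyl group, so incomplete conversion and competing oxidative degradation to dark polymeric material are to be expected. Attack ortho to the phenol instead of para is a minor risk. Fallback, from 2, returning at 4: oxidation of 2 with Fremy's salt, K2[ON(SO3)2], in buffered aqueous acetone to the para-quinone 2-acetyl-3,5-bis(benzyloxy)cyclohexa-2,5-diene-1,4-dione F3, followed by reduction with Na2S2O4. The oxygen is then introduced at the quinone oxidation level by a radical oxidation and not by electrophilic persulfate.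

Step 4. The acid-promoted closure may be accompanied by loss of the 5-O-benzyl group, which is activated by the peri carbonyl. The amide acetal may also O-methylate the phenol in competition with enaminone formation. Fallback, from 5, returning at 7: Claisen formylation of 5 (NaH, ethyl formate, THF) to racemic 5,7-bis(benzyloxy)-2-hydroxy-6-methoxychroman-4-one F4, then dehydration with catalytic toluenesulfonic acid in toluene at rt.

Step 7. Over-reduction of the C2=C3 bond to the flavanone may set in before the last benzyl ether is cleaved, and the product may be lost by adsorption on the catalyst or by air oxidation of ring B. Fallback, from 10, returning at 11: Lewis-acid debenzylation with BCl3 and pentamethylbenzene as cation scavenger in CH2Cl2 at −78 °C, which involves no hydrogen and should leave the methyl ethers intact at that temperature; it makes no new intermediate.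

## Further compounds

F1 | step 6 | 4-(benzyloxy)-2,5-dimethoxybenzaldehyde | COc1cc(C=O)c(OC)cc1OCc1ccccc1
F2 | step 6 | (E)-1-[2,4-bis(benzyloxy)-6-hydroxy-3-methoxyphenyl]-3-[4-(benzyloxy)-2,5-dimethoxyphenyl]prop-2-en-1-one | COc1cc(/C=C/C(=O)c2c(O)cc(OCc3ccccc3)c(OC)c2OCc2ccccc2)c(OC)cc1OCc1ccccc1
F3 | step 2 | 2-acetyl-3,5-bis(benzyloxy)cyclohexa-2,5-diene-1,4-dione | CC(=O)C1=C(OCc2ccccc2)C(=O)C(OCc2ccccc2)=CC1=O
F4 | step 4 | 5,7-bis(benzyloxy)-2-hydroxy-6-methoxychroman-4-one (racemic) | O=C1CC(O)Oc2cc(OCc3ccccc3)c(OC)c(OCc3ccccc3)c12
F0 | step 7 | none | none
A1 | alternative 1 | 4-(benzyloxy)-2,5-dimethoxybenzoyl chloride | COc1cc(C(Cl)=O)c(OC)cc1OCc1ccccc1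
A2 | alternative 1 | 2-acetyl-3,5-bis(benzyloxy)-4-methoxyphenyl 4-(benzyloxy)-2,5-dimethoxybenzoate | CC(=O)c1c(OC(=O)c2cc(OC)c(OCc3ccccc3)cc2OC)cc(OCc2ccccc2)c(OC)c1OCc1ccccc1
A3 | alternative 1 | 1-[2,4-bis(benzyloxy)-6-hydroxy-3-methoxyphenyl]-3-[4-(benzyloxy)-2,5-dimethoxyphenyl]propane-1,3-dione | O=C(CC(=O)c1cc(OC)c(OCc2ccccc2)cc1OC)c1c(O)cc(OCc2ccccc2)c(OC)c1OCc1ccccc1
A4 | alternative 2 | 3,5-bis(benzyloxy)-2-iodo-4-methoxyphenol | Oc1cc(OCc2ccccc2)c(OC)c(OCc2ccccc2)c1I
A5 | alternative 2 | 1-(benzyloxy)-4-ethynyl-2,5-dimethoxybenzene | C#Cc1cc(OC)c(OCc2ccccc2)cc1OC
A6 | alternative 3 | 3,5-bis(benzyloxy)-4-methoxyphenol | Oc1cc(OCc2ccccc2)c(OC)c(OCc2ccccc2)c1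
A7 | alternative 3 | ethyl 3-[4-(benzyloxy)-2,5-dimethoxyphenyl]prop-2-ynoate | CCOC(=O)C#Cc1cc(OC)c(OCc2ccccc2)cc1OC
A8 | alternative 3 | (Z)-3-[3,5-bis(benzyloxy)-4-methoxyphenoxy]-3-[4-(benzyloxy)-2,5-dimethoxyphenyl]prop-2-enoic acid | OC(=O)/C=C(/c1cc(OC)c(OCc2ccccc2)cc1OC)Oc1cc(OCc2ccccc2)c(OC)c(OCc2ccccc2)c1
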